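I began by counting, taking one coupling partner for each product formed. To use up both substrates, the flask would have to bring 66.7 % of its charged partner into product, so that was the opposite outcome to test.

common to all: left-handed substrate 0.25 M; right-handed substrate 0.25 M; free catalyst 2.5 mol%

| run | coupling partner | impurity | remark | time |
|---|---|---|---|---|
| north | 3 equiv | 0.34 mM | run made earlier |  |
| east | 3 equiv | 1.3 mM | run made earlier |  |
| west | 1.5 equiv | 0.67 mM | run made earlier |  |
| flask | 3.00 equiv | 0.67 mM |  | 12 h |

- north (time / h: left-handed product / %, right-handed product / %, left-handed substrate / %): 0.833: 25.2, 9.8, 28.7; 2.50: 32.5, 12.6, 26.2; 5.00: 33.9, 13.7, 26.6; 8.00: 33.8, 13.8, 26.6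
- east (time / h: left-handed product / %, right-handed product / %, left-handed substrate / %): 0.500: 17.8, 7.2, 34.8; 1.33: 26.7, 10.4, 29.0; 3.00: 30.1, 11.2, 29.0; 8.00: 30.4, 11.8, 28.7
- west (time / h: left-handed product / %, right-handed product / %, left-handed substrate / %): 2.00: 17.8, 6.5, 36.8; 4.00: 18.4, 6.8, 36.7; 5.00: 19.2, 6.9, 36.7; 8.00: 18.5, 7.0, 37.1

(each reading ± 0.3 percentage points)

- left-handed product and right-handed product together, in percent of the left-handed substrate and right-handed substrate charged together, at 12 h
- excess of left-handed product over right-handed product in the product at 12 h
- whether the exchange between left-handed substrate and right-handed substrate keeps pace with the reaction: how far the product's excess at 12 h gets from its value without exchange to its value with instant exchange (above 80 % keeps pace, below 20 % hardly takes part, else lags behind)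

- free catalyst is single-handed; left-handed substrate and right-handed substrate are mirror images of each other, charged as a racemate, each of them at the stated concentration
- what was read earlier has a scatter of 0.3 percentage points, one standard deviation
- an excess is the difference of the two amounts in percent of their sum
- an excess is below zero if the other one leads

The readings at 8.00 h lay on flat plateaus in north, east and west, so I reckoned from those rows:

share = 2 × (both products, as a fraction of both substrates charged) / equivalents of partner

north: 31.7 %

east: 28.1 %

west: 34.0 %

Going in a straight line between north and east, to the impurity of the flask:

flask share: 30.5 %

flask yield = share × equivalents / 2 = 45.7 %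

This partner's share, the fraction of charged partner found in product, is a mean over the whole run. For the flask it came to about half of what full consumption needs, so I expected substrate left over. West's share stood above north's, and its left-handed substrate also ended higher, at 37.1 % against 26.6 %. I therefore compared shares between similar partner charges.

The forecast gave 45.5 %, an excess of 43.5 %, and lags behind: “so exchange lags behind”.

The flask gives 45.5 % and an excess of 43.2 %, and the exchange lags behind, getting 50 % of the way.

    coupling partner + free catalyst + left-handed substrate → free catalyst + left-handed product (k = 0.0930 /M²/s)
    coupling partner + free catalyst + right-handed substrate → free catalyst + right-handed product (k = 0.0320 /M²/s)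
    left-handed substrate ⇌ right-handed substrate (k = 2.10 × 10⁻⁴ /s)
    coupling partner → decomposed reagent (k = 2.90 × 10⁻⁴ /s)
    free catalyst + impurity → spent catalyst (k = 43.0 /M/s)

The flask's share is 30.3 %, against my 30.5 %. Coupling partner stands at 0 % at 12.0 h while left-handed substrate keeps 55 % of its charge, so partner is the limiting reagent despite its excess. The turning of coupling partner into decomposed reagent is the main reason that the flask stops short of full conversion: without that step, 99.0 % of the two substrates charged together reacts instead of 45.5 %. The neighbour with 1.20 equiv of partner has west's impurity but less partner; west's share, carried over to that charge, gives a yield of 20.4 %, and that neighbour flask gives 20.8 %.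

All runs are calculated on assumed constants; scatter was added.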